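What does the 22 mM flask hold at 12 min, and how much of it is complex with one exchanged, which neither earlier run measured?

| flask | starting complex | incoming ligand | leaving ligand | remark | time |
|---|---|---|---|---|---|
| summer | 11 mM (fed, over 50 s) | 0.50 equiv | 2 equiv | run made earlier; the fed solution adds 1.0 times the starting volume |  |
| noon | 16 mM (fed, over 50 s) | 0.50 equiv | 2 equiv | run made earlier; the fed solution adds 1.0 times the starting volume |  |
| flask | 22 mM (fed, over 50 s) | 0.500 equiv | 2.00 equiv | the fed solution adds 1.0 times the starting volume | 12 min |

| run | time / min | starting complex / % | complex with two exchanged / % |
|---|---|---|---|
| summer | 0.500 | 38.3 | 3.1 |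
| summer | 1.00 | 59.6 | 6.3 |
| summer | 2.00 | 55.2 | 13.7 |
| summer | 4.00 | 53.1 | 16.8 |
| summer | 8.00 | 52.8 | 16.8 |
| noon | 0.667 | 47.7 | 5.2 |
| noon | 2.00 | 52.8 | 14.5 |
| noon | 3.00 | 52.9 | 17.2 |
| noon | 5.00 | 53.1 | 17.5 |
| noon | 8.00 | 52.1 | 17.0 |

(readings scatter by 0.5 percentage points)

- charges are per starting volume, the dose included; the dosed solution carries all of it
- what has gone from starting complex into another species counts as reacted, even if it can come back
- the reaction counts as stopped when no species that holds the starting complex changes by six tenths of a point or more over the second half of the time
- percentages count the whole charge, also what has not yet gone in

- which holds at 12 min: what has brought the reaction to rest, or that it has not come to rest (forward and back rates have come level / it is still moving / all of the starting complex has reacted / the incoming ligand has run out first)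
- how much of the starting complex has reacted by 12 min
- how much complex with two exchanged there is at 12 min, in percent of the starting complex charged
- how much complex with one exchanged there is at 12 min, in percent of the starting complex charged

The summer and noon runs levelled off alike. Their late readings of starting complex averaged 52.8%, and those of complex with two exchanged averaged 17.1%. So I expected this flask to come to the same rest, with forward and back rates level and 47.2% reacted.

Subtraction could not safely give complex with one exchanged. Each complex with one exchanged holds one incoming ligand, and each complex with two exchanged holds two. Incoming ligand was the limiting reagent by charge, at 0.500 equiv. I reckoned 15.9% and called this the ligand room: the incoming ligand charged, less twice [complex with two exchanged], both in percent of the starting complex charged. So [complex with one exchanged] had to stay within the room. On these scattered readings, about 14.2% or more of the reacted share then had to sit in a form holding no incoming ligand.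

The forecast gave forward and back rates have come level, 47.1% reacted, 17.2% with two exchanged and 29.9% with one exchanged: “Mass balance then gives one-exchanged about 30%.” Its figure for complex with one exchanged stood above my ligand room.

This flask gave forward and back rates have come level, with 47.4% reacted, 17.2% with two exchanged and 6.78% with one exchanged, which is less than the room.

    starting complex ⇌ dormant form (K = 0.420, k = 0.450 s⁻¹)
    starting complex + incoming ligand ⇌ leaving ligand + complex with one exchanged (K = 6.60, k = 3.60 L mol⁻¹ s⁻¹)
    complex with one exchanged + incoming ligand ⇌ leaving ligand + complex with two exchanged (K = 130, k = 23.0 L mol⁻¹ s⁻¹)
    complex with two exchanged + incoming ligand ⇌ leaving ligand + complex with three exchanged (K = 3.90, k = 24.0 L mol⁻¹ s⁻¹)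

In this flask the ligand room, taken from its own complex with two exchanged, was 15.6%, and the dormant form, which holds no incoming ligand, stood at 22.1%. The neighbour flask with 0.300 equiv of incoming ligand reckons the same way. Its room was 10.2%, and its complex with one exchanged stood lower than that, at 5.45%, with 40.8% reacted and 9.89% with two exchanged. That required at least 20.7% without incoming ligand, and its dormant form held 24.9%.

(Readings and results stem from a simulated flask from invented constants, noise included.)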